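**Retrosynthetic overview**
- The target comes from desilylation of its triethylsilyl ether, which comes from enantioselective Davis hydroxylation of the sodium enolate of a racemic 2-alkyl-4-methylbenzofuran-3(2H)-one. The C2–O bond and the only stereocentre are made second to last.
- That ketone comes from palladium-mediated deallylation–decarboxylation of a C2-quaternary allyl β-keto ester. The ester blocks C2, so only the side-chain methyl ketone can enolise.
- Key C–C bond (C9′–C10′): intermolecular aldol addition of the methyl enone lithium enolate to 2-methyl-2-(triethylsilyloxy)propanal, then dehydration to the (E)-dienone.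
- C2–C1′ bond: C-alkylation of allyl 3-hydroxy-4-methylbenzofuran-2-carboxylate with a C11 allylic bromide made from geranyl acetate (epoxidation, periodate cleavage, Wittig).
- Rings: the benzene ring is bought (6-methylsalicylic acid). The furanone ring (ring B) is closed by Dieckmann condensation before fragment union. No ring is formed afterwards.

Assumption: the C2 hemiketal is taken to be configurationally stable in neutral or weakly acidic media (under base it can epimerise through the ring-opened 1,2-diketone), so it is created in the penultimate step and not exposed to base afterwards.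

**Route**

Step 1
Reactants: 1 geranyl acetate [(2E)-3,7-dimethylocta-2,6-dien-1-yl acetate]
Product: 2 (2E)-5-(3,3-dimethyloxiran-2-yl)-3-methylpent-2-en-1-yl acetate (racemic epoxide)
Conditions: mCPBA (1.05 equiv), CH2Cl2, 0 °C
Reagents that add atoms: 3-chloroperbenzoic acid (mCPBA), OOC(=O)c1cccc(Cl)c1
Why: Prilezhaev epoxidation attacks the electron-rich terminal trisubstituted alkene much faster than the 2,3-alkene, which is deactivated by the allylic acetate; the racemic epoxide centre is destroyed in step 2.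

Step 2
Reactants: 2 (2E)-5-(3,3-dimethyloxiran-2-yl)-3-methylpent-2-en-1-yl acetate
Product: 3 (2E)-3-methyl-6-oxohex-2-en-1-yl acetate
Conditions: H5IO6 (1.2 equiv), THF/H2O, 0 °C to rt
Reagents that add atoms: none
Why: Periodic acid opens the epoxide to the diol in situ and cleaves it (Malaprade glycol cleavage) to the aldehyde and acetone, leaving the acetate and the E-alkene untouched; the aldehyde oxygen is the former epoxide oxygen.

Step 3
Reactants: 4 3-bromobutan-2-one (racemic)
Product: 6 3-(triphenylphosphoranylidene)butan-2-one, via phosphonium bromide 5 (not isolated)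
Conditions: PPh3, toluene, 80 °C; then aq. NaOH, CH2Cl2, rt
Reagents that add atoms: triphenylphosphine, c1ccc(cc1)P(c1ccccc1)c1ccccc1
Why: SN2 quaternisation of the phosphine by the α-bromoketone followed by deprotonation of the acidic phosphonium salt gives the isolable carbonyl-stabilised Wittig ylide.

Step 4
Reactants: 3 (2E)-3-methyl-6-oxohex-2-en-1-yl acetate; 6 3-(triphenylphosphoranylidene)butan-2-one
Product: 7 (2E,6E)-3,7-dimethyl-8-oxonona-2,6-dien-1-yl acetate
Conditions: toluene, 90 °C
Reagents that add atoms: none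
Why: Wittig olefination with a stabilised α-branched acyl ylide gives the (E)-trisubstituted enone (typically >95:5), which sets the 6E geometry.

Step 5
Reactants: 7 (2E,6E)-3,7-dimethyl-8-oxonona-2,6-dien-1-yl acetate
Product: 8 (3E,7E)-9-hydroxy-3,7-dimethylnona-3,7-dien-2-one
Conditions: K2CO3 (0.2 equiv), MeOH, 0 °C to rt
Reagents that add atoms: none
Why: Base-catalysed transesterification (Zemplén-type methanolysis) removes the acetate, and the hindered α,β-disubstituted enone is not lastingly attacked by methoxide.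

Step 6
Reactants: 8 (3E,7E)-9-hydroxy-3,7-dimethylnona-3,7-dien-2-one
Product: 9 (3E,7E)-9-bromo-3,7-dimethylnona-3,7-dien-2-one
Conditions: CBr4, PPh3, CH2Cl2, 0 °C
Reagents that add atoms: carbon tetrabromide, BrC(Br)(Br)Br
Why: Appel bromination converts the primary allylic alcohol to the bromide by SN2 displacement under neutral conditions, without allylic transposition or E/Z scrambling.

Step 7
Reactants: 10 2-hydroxy-6-methylbenzoic acid (6-methylsalicylic acid)
Product: 11 allyl 2-hydroxy-6-methylbenzoate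
Conditions: allyl bromide, KHCO3, DMF, rt
Reagents that add atoms: allyl bromide, C=CCBr
Why: The weak base forms only the carboxylate, which is O-alkylated by allyl bromide (SN2 esterification) while the hydrogen-bonded phenol stays free.

Step 8
Reactants: 11 allyl 2-hydroxy-6-methylbenzoate
Product: 12 allyl 2-[2-(allyloxy)-2-oxoethoxy]-6-methylbenzoate
Conditions: allyl bromoacetate, K2CO3, acetone, reflux
Reagents that add atoms: allyl bromoacetate, C=CCOC(=O)CBr
Why: Williamson etherification of the phenoxide with the reactive α-bromo ester.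

Step 9
Reactants: 12 allyl 2-[2-(allyloxy)-2-oxoethoxy]-6-methylbenzoate
Product: 13 allyl 3-hydroxy-4-methyl-1-benzofuran-2-carboxylate (enol form of the β-keto ester)
Conditions: KOtBu (1.2 equiv), THF, 0 °C to rt; then aq. HCl
Reagents that add atoms: none
Why: Dieckmann condensation closes ring B onto the neighbouring benzoate and is driven forward by the stabilised product enolate; both esters are allyl, so alkoxide exchange is inconsequential.

Step 10
Reactants: 14 methyl 2-hydroxy-2-methylpropanoate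
Product: 15 methyl 2-methyl-2-(triethylsilyloxy)propanoate
Conditions: Et3SiOTf, 2,6-lutidine, CH2Cl2, 0 °C
Reagents that add atoms: triethylsilyl trifluoromethanesulfonate, CC[Si](CC)(CC)OS(=O)(=O)C(F)(F)F
Why: Silylation of the hindered tertiary alcohol needs the reactive silyl triflate with a non-nucleophilic base.

Step 11
Reactants: 15 methyl 2-methyl-2-(triethylsilyloxy)propanoate
Product: 16 2-methyl-2-(triethylsilyloxy)propanal
Conditions: i-Bu2AlH (1.1 equiv), CH2Cl2, −78 °C; then H2O
Reagents that add atoms: none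
Why: Partial ester reduction stops at the aldehyde because the α-silyloxy tetrahedral aluminate is stable at −78 °C until work-up.

Step 12
Reactants: 13 allyl 3-hydroxy-4-methyl-1-benzofuran-2-carboxylate; 9 (3E,7E)-9-bromo-3,7-dimethylnona-3,7-dien-2-one
Product: 17 allyl 2-[(2E,6E)-3,7-dimethyl-8-oxonona-2,6-dien-1-yl]-4-methyl-3-oxo-2,3-dihydro-1-benzofuran-2-carboxylate (racemic)
Conditions: K2CO3, acetone, rt
Reagents that add atoms: none
Why: The doubly stabilised potassium enolate is alkylated once at carbon by the soft primary allylic bromide (SN2 C-alkylation), giving a racemic quaternary C2 that can no longer enolise and is erased in step 15.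

Step 13
Reactants: 17 allyl 2-[(2E,6E)-3,7-dimethyl-8-oxonona-2,6-dien-1-yl]-4-methyl-3-oxo-2,3-dihydro-1-benzofuran-2-carboxylate; 16 2-methyl-2-(triethylsilyloxy)propanal
Product: 19 allyl 2-[(2E,6E)-10-hydroxy-3,7,11-trimethyl-8-oxo-11-(triethylsilyloxy)dodeca-2,6-dien-1-yl]-4-methyl-3-oxo-2,3-dihydro-1-benzofuran-2-carboxylate (diastereomer mixture at C2/C10′), via lithium enolate 18 (not isolated)
Conditions: LiN(SiMe3)2 (1.1 equiv), THF, −78 °C; then 16, −78 °C; AcOH quench at −78 °C
Reagents that add atoms: lithium bis(trimethylsilyl)amide, [Li]N([Si](C)(C)C)[Si](C)(C)C (lithium stays in 18 only)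
Why: Key intermolecular crossed aldol addition: with C2 blocked the only acidic site is the α′-methyl of the enone, whose kinetic lithium enolate adds to the non-enolisable α-silyloxy aldehyde; the new carbinol centre is formed without control and removed in step 14.

Step 14
Reactants: 19 allyl 2-[(2E,6E)-10-hydroxy-3,7,11-trimethyl-8-oxo-11-(triethylsilyloxy)dodeca-2,6-dien-1-yl]-4-methyl-3-oxo-2,3-dihydro-1-benzofuran-2-carboxylate
Product: 21 allyl 4-methyl-3-oxo-2-[(2E,6E,9E)-3,7,11-trimethyl-8-oxo-11-(triethylsilyloxy)dodeca-2,6,9-trien-1-yl]-2,3-dihydro-1-benzofuran-2-carboxylate (racemic), via mesylate 20 (not isolated)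
Conditions: MsCl, Et3N, CH2Cl2, 0 °C; then DBU, rt
Reagents that add atoms: methanesulfonyl chloride, CS(=O)(=O)Cl (its atoms stay in 20 only)
Why: Mesylation and E1cB elimination of the β-mesyloxy ketone complete the aldol condensation and give the thermodynamically favoured conjugated (9E)-enone.

Step 15
Reactants: 21 allyl 4-methyl-3-oxo-2-[(2E,6E,9E)-3,7,11-trimethyl-8-oxo-11-(triethylsilyloxy)dodeca-2,6,9-trien-1-yl]-2,3-dihydro-1-benzofuran-2-carboxylate
Product: 23 4-methyl-2-[(2E,6E,9E)-3,7,11-trimethyl-8-oxo-11-(triethylsilyloxy)dodeca-2,6,9-trien-1-yl]-1-benzofuran-3(2H)-one (racemic), via β-keto acid 22 (not isolated)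
Conditions: Pd(OAc)2 (5 mol %), PPh3 (20 mol %), HCO2H, Et3N, THF, rt
Reagents that add atoms: none
Why: Tsuji deallylation–decarboxylation: zerovalent palladium formed in situ ionises the allyl ester, formate reduces the π-allyl complex to propene, and the quaternary β-keto acid loses CO2 at room temperature.

Step 16
Reactants: 23 4-methyl-2-[(2E,6E,9E)-3,7,11-trimethyl-8-oxo-11-(triethylsilyloxy)dodeca-2,6,9-trien-1-yl]-1-benzofuran-3(2H)-one
Product: 25 (2R)-2-hydroxy-4-methyl-2-[(2E,6E,9E)-3,7,11-trimethyl-8-oxo-11-(triethylsilyloxy)dodeca-2,6,9-trien-1-yl]-1-benzofuran-3(2H)-one, via sodium enolate 24 (not isolated)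
Conditions: NaN(SiMe3)2 (1.05 equiv), THF, −78 °C; then (+)-[(8,8-dichlorocamphoryl)sulfonyl]oxaziridine (1.3 equiv), −78 °C; AcOH quench at −78 °C
Reagents that add atoms: (+)-[(8,8-dichlorocamphoryl)sulfonyl]oxaziridine, CC1(C)[C@@H]2CC[C@]13CS(=O)(=O)N4O[C@@]34C2(Cl)Cl; sodium bis(trimethylsilyl)amide, [Na]N([Si](C)(C)C)[Si](C)(C)C (sodium stays in 24 only)
Why: Davis enantioselective enolate hydroxylation: the far more acidic C2–H is removed selectively (the dienone has no α-hydrogen), and the chiral N-sulfonyloxaziridine delivers oxygen to one face of the planar enolate, predicted by analogy with 2-substituted 1-tetralone enolates to give the (R)-hemiketal.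

Step 17
Reactants: 25 (2R)-2-hydroxy-4-methyl-2-[(2E,6E,9E)-3,7,11-trimethyl-8-oxo-11-(triethylsilyloxy)dodeca-2,6,9-trien-1-yl]-1-benzofuran-3(2H)-one
Product: 26 (2R)-2-hydroxy-2-[(2E,6E,9E)-11-hydroxy-3,7,11-trimethyl-8-oxododeca-2,6,9-trien-1-yl]-4-methyl-1-benzofuran-3(2H)-one (target)
Conditions: HF·pyridine, pyridine, THF, 0 °C to rt
Reagents that add atoms: none
Why: Fluoride-mediated desilylation under buffered, weakly acidic conditions cleaves the tertiary triethylsilyl ether without touching the dienone or opening the hemiketal, so the C2 configuration is retained.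

**Compound list**

1 | geranyl acetate | CC(=O)OC/C=C(\C)CCC=C(C)C | starting material
2 | (2E)-5-(3,3-dimethyloxiran-2-yl)-3-methylpent-2-en-1-yl acetate (racemic) | CC(=O)OC/C=C(\C)CCC1OC1(C)C | intermediate
3 | (2E)-3-methyl-6-oxohex-2-en-1-yl acetate | CC(=O)OC/C=C(\C)CCC=O | intermediate
4 | 3-bromobutan-2-one (racemic) | CC(Br)C(C)=O | starting material
5 | (3-oxobutan-2-yl)triphenylphosphonium bromide | CC(C(C)=O)[P+](c1ccccc1)(c1ccccc1)c1ccccc1.[Br-] | intermediate (not isolated)
6 | 3-(triphenylphosphoranylidene)butan-2-one | CC(=O)C(C)=P(c1ccccc1)(c1ccccc1)c1ccccc1 | intermediate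
7 | (2E,6E)-3,7-dimethyl-8-oxonona-2,6-dien-1-yl acetate | CC(=O)OC/C=C(\C)CC/C=C(\C)C(C)=O | intermediate
8 | (3E,7E)-9-hydroxy-3,7-dimethylnona-3,7-dien-2-one | OC/C=C(\C)CC/C=C(\C)C(C)=O | intermediate
9 | (3E,7E)-9-bromo-3,7-dimethylnona-3,7-dien-2-one | BrC/C=C(\C)CC/C=C(\C)C(C)=O | intermediate
10 | 2-hydroxy-6-methylbenzoic acid | Cc1cccc(O)c1C(=O)O | starting material
11 | allyl 2-hydroxy-6-methylbenzoate | Cc1cccc(O)c1C(=O)OCC=C | intermediate
12 | allyl 2-[2-(allyloxy)-2-oxoethoxy]-6-methylbenzoate | Cc1cccc(OCC(=O)OCC=C)c1C(=O)OCC=C | intermediate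
13 | allyl 3-hydroxy-4-methyl-1-benzofuran-2-carboxylate | Cc1cccc2oc(C(=O)OCC=C)c(O)c12 | intermediate
14 | methyl 2-hydroxy-2-methylpropanoate | COC(=O)C(C)(C)O | starting material
15 | methyl 2-methyl-2-(triethylsilyloxy)propanoate | COC(=O)C(C)(C)O[Si](CC)(CC)CC | intermediate
16 | 2-methyl-2-(triethylsilyloxy)propanal | O=CC(C)(C)O[Si](CC)(CC)CC | intermediate
17 | allyl 2-[(2E,6E)-3,7-dimethyl-8-oxonona-2,6-dien-1-yl]-4-methyl-3-oxo-2,3-dihydro-1-benzofuran-2-carboxylate (racemic) | C=CCOC(=O)C1(C/C=C(\C)CC/C=C(\C)C(C)=O)Oc2cccc(C)c2C1=O | intermediate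
18 | lithium enolate of 17 at the methyl ketone | C=CCOC(=O)C1(C/C=C(\C)CC/C=C(\C)C(=C)O[Li])Oc2cccc(C)c2C1=O | intermediate (not isolated)
19 | allyl 2-[(2E,6E)-10-hydroxy-3,7,11-trimethyl-8-oxo-11-(triethylsilyloxy)dodeca-2,6-dien-1-yl]-4-methyl-3-oxo-2,3-dihydro-1-benzofuran-2-carboxylate (diastereomer mixture) | C=CCOC(=O)C1(C/C=C(\C)CC/C=C(\C)C(=O)CC(O)C(C)(C)O[Si](CC)(CC)CC)Oc2cccc(C)c2C1=O | intermediate
20 | C10′ methanesulfonate of 19 | C=CCOC(=O)C1(C/C=C(\C)CC/C=C(\C)C(=O)CC(OS(C)(=O)=O)C(C)(C)O[Si](CC)(CC)CC)Oc2cccc(C)c2C1=O | intermediate (not isolated)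
21 | allyl 4-methyl-3-oxo-2-[(2E,6E,9E)-3,7,11-trimethyl-8-oxo-11-(triethylsilyloxy)dodeca-2,6,9-trien-1-yl]-2,3-dihydro-1-benzofuran-2-carboxylate (racemic) | C=CCOC(=O)C1(C/C=C(\C)CC/C=C(\C)C(=O)/C=C/C(C)(C)O[Si](CC)(CC)CC)Oc2cccc(C)c2C1=O | intermediate
22 | 4-methyl-3-oxo-2-[(2E,6E,9E)-3,7,11-trimethyl-8-oxo-11-(triethylsilyloxy)dodeca-2,6,9-trien-1-yl]-2,3-dihydro-1-benzofuran-2-carboxylic acid | OC(=O)C1(C/C=C(\C)CC/C=C(\C)C(=O)/C=C/C(C)(C)O[Si](CC)(CC)CC)Oc2cccc(C)c2C1=O | intermediate (not isolated)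
23 | 4-methyl-2-[(2E,6E,9E)-3,7,11-trimethyl-8-oxo-11-(triethylsilyloxy)dodeca-2,6,9-trien-1-yl]-1-benzofuran-3(2H)-one (racemic) | C/C(=C\CC1Oc2cccc(C)c2C1=O)CC/C=C(\C)C(=O)/C=C/C(C)(C)O[Si](CC)(CC)CC | intermediate
24 | sodium enolate of 23 (sodium 3-oxidobenzofuran) | [Na]Oc1c(C/C=C(\C)CC/C=C(\C)C(=O)/C=C/C(C)(C)O[Si](CC)(CC)CC)oc2cccc(C)c12 | intermediate (not isolated)
25 | (2R)-2-hydroxy-4-methyl-2-[(2E,6E,9E)-3,7,11-trimethyl-8-oxo-11-(triethylsilyloxy)dodeca-2,6,9-trien-1-yl]-1-benzofuran-3(2H)-one | C/C(=C\C[C@@]1(O)Oc2cccc(C)c2C1=O)CC/C=C(\C)C(=O)/C=C/C(C)(C)O[Si](CC)(CC)CC | intermediate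
26 | (2R)-2-hydroxy-2-[(2E,6E,9E)-11-hydroxy-3,7,11-trimethyl-8-oxododeca-2,6,9-trien-1-yl]-4-methyl-1-benzofuran-3(2H)-one | C/C(=C\C[C@@]1(O)Oc2cccc(C)c2C1=O)CC/C=C(\C)C(=O)/C=C/C(C)(C)O | target

**Totals and risks**

Total step count: 17. Longest linear sequence: 11 steps (steps 1, 2, 4, 5, 6, 12, 13, 14, 15, 16, 17).

The three steps most likely to fail:

Step 16 (enantioselective hydroxylation). The facial sense is assigned only by analogy with 2-substituted 1-tetralone enolates, and the sodium hemiketal alkoxide formed first may open to the phenoxide–diketone and lose enantiopurity before the cold quench. If the sense alone is wrong, the enantiomeric oxaziridine is used. The approach-changing fallback is resolution. It sets out from 23: hydroxylation with achiral 3-phenyl-2-(phenylsulfonyl)oxaziridine (NaN(SiMe3)2, THF, −78 °C, through enolate 24) gives the racemic hemiketal silyl ether F1. Preparative HPLC on a chiral stationary phase (cellulose tris(3,5-dimethylphenylcarbamate)) separates 25 from its (2S)-enantiomer F2, which is racemised back to F1 with catalytic Et3N through the ring-opened diketone and recycled. The fallback comes back to the route at 25.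

Step 12 (C- versus O-alkylation). The enolate of 13 is ambident and partly aromatic, so the 3-allyloxybenzofuran may form instead. The fallback replaces SN2 alkylation by a zerovalent-palladium π-allyl substitution, in which such β-keto ester enolates react at carbon. An allyl ester cannot be carried through that chemistry, so the fallback sets out from 13, which is transesterified (MeOH, cat. H2SO4, reflux) to methyl 3-hydroxy-4-methyl-1-benzofuran-2-carboxylate F3. F3 is coupled with the allylic acetate 7 (Pd(PPh3)4 5 mol %, K2CO3, THF, 50 °C) to give the C-allylated methyl ester F4. The methyl series then repeats steps 13 and 14 through the lithium enolate F5, the aldol adduct F6 and the mesylate F7 to the dienone methyl ester F8. Krapcho demethoxycarbonylation of F8 (LiCl, wet DMSO, 120 °C) comes back to the route at 23.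

Step 13 (aldol addition). Incomplete or unselective enolisation, attack of the enolate on the electrophilic C3 ketone or allyl ester, or silyl migration in the lithium aldolate could lower the yield. The fallback is a Lewis-acid Mukaiyama aldol with no strong base and no free alkoxide. It sets out from 17, which is soft-enolised (Me3SiOTf, Et3N, CH2Cl2, 0 °C) to the trimethylsilyl enol ether F9. F9 is added to 16 with BF3·OEt2 in CH2Cl2 at −78 °C, and aqueous work-up comes back to the route at 19.

**Further compounds**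

F1 | step 16 | racemic 2-hydroxy-4-methyl-2-[(2E,6E,9E)-3,7,11-trimethyl-8-oxo-11-(triethylsilyloxy)dodeca-2,6,9-trien-1-yl]-1-benzofuran-3(2H)-one | C/C(=C\CC1(O)Oc2cccc(C)c2C1=O)CC/C=C(\C)C(=O)/C=C/C(C)(C)O[Si](CC)(CC)CC
F2 | step 16 | (2S)-2-hydroxy-4-methyl-2-[(2E,6E,9E)-3,7,11-trimethyl-8-oxo-11-(triethylsilyloxy)dodeca-2,6,9-trien-1-yl]-1-benzofuran-3(2H)-one | C/C(=C\C[C@]1(O)Oc2cccc(C)c2C1=O)CC/C=C(\C)C(=O)/C=C/C(C)(C)O[Si](CC)(CC)CC
F3 | step 12 | methyl 3-hydroxy-4-methyl-1-benzofuran-2-carboxylate | COC(=O)c1oc2cccc(C)c2c1O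
F4 | step 12 | methyl 2-[(2E,6E)-3,7-dimethyl-8-oxonona-2,6-dien-1-yl]-4-methyl-3-oxo-2,3-dihydro-1-benzofuran-2-carboxylate (racemic) | COC(=O)C1(C/C=C(\C)CC/C=C(\C)C(C)=O)Oc2cccc(C)c2C1=O
F5 | step 12 | lithium enolate of F4 at the methyl ketone | COC(=O)C1(C/C=C(\C)CC/C=C(\C)C(=C)O[Li])Oc2cccc(C)c2C1=O
F6 | step 12 | methyl 2-[(2E,6E)-10-hydroxy-3,7,11-trimethyl-8-oxo-11-(triethylsilyloxy)dodeca-2,6-dien-1-yl]-4-methyl-3-oxo-2,3-dihydro-1-benzofuran-2-carboxylate (diastereomer mixture) | COC(=O)C1(C/C=C(\C)CC/C=C(\C)C(=O)CC(O)C(C)(C)O[Si](CC)(CC)CC)Oc2cccc(C)c2C1=O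
F7 | step 12 | C10′ methanesulfonate of F6 | COC(=O)C1(C/C=C(\C)CC/C=C(\C)C(=O)CC(OS(C)(=O)=O)C(C)(C)O[Si](CC)(CC)CC)Oc2cccc(C)c2C1=O
F8 | step 12 | methyl 4-methyl-3-oxo-2-[(2E,6E,9E)-3,7,11-trimethyl-8-oxo-11-(triethylsilyloxy)dodeca-2,6,9-trien-1-yl]-2,3-dihydro-1-benzofuran-2-carboxylate (racemic) | COC(=O)C1(C/C=C(\C)CC/C=C(\C)C(=O)/C=C/C(C)(C)O[Si](CC)(CC)CC)Oc2cccc(C)c2C1=O
F9 | step 13 | trimethylsilyl enol ether of 17 at the methyl ketone | C=CCOC(=O)C1(C/C=C(\C)CC/C=C(\C)C(=C)O[Si](C)(C)C)Oc2cccc(C)c2C1=O
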